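Numbering: C1(OBz)–C2=C3–C4(OBz)–C5(OH)–C6(OH)(C7H2OH). The plan deletes C2: the cyclohexene comes from a cyclopentanone (C1 carbonyl, C3 methylene) whose C4, C5 and C6 stereocentres are built from (R)-4-silyloxycyclopentenone. In the key step FeCl3 oxidises a 1-siloxybicyclo[3.1.0]hexane; the strained C1–C3 fusion bond breaks, C3 is chlorinated and HCl is lost, so the six-membered ring and the C2=C3 enone arise in one operation. It exploits quaternary C6, which forces enolisation toward C3, and the strain of the C1–C2–C3 cyclopropane. The precursor is that cyclopropane with O4 silylated, O5 as methoxymethyl ether and O6/O7 as acetonide.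

Key step: step 9

Remark: "top" means the ring face that carries O4; the target is taken as (1S,4R,5R,6S) in this numbering, with O1, O4, O5 and C7 on top and O6 below.

Step 1
Reactants: 1 (R)-4-(tert-butyldimethylsilyloxy)cyclopent-2-en-1-one; 2 formaldehyde
Product: 3 (R)-4-(tert-butyldimethylsilyloxy)-2-(hydroxymethyl)cyclopent-2-en-1-one
Conditions: 37% aqueous HCHO, imidazole, THF/H2O, rt
Reagents that add atoms: formaldehyde, C=O
Why: Morita–Baylis–Hillman reaction in which reversible conjugate addition of imidazole gives an enolate that adds to formaldehyde at the α-carbon (future C6) and then expels the catalyst, so C7 is installed without touching C4 and in a medium too weakly basic to eliminate the silyloxy group.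

Step 2
Reactants: 3 (R)-4-(tert-butyldimethylsilyloxy)-2-(hydroxymethyl)cyclopent-2-en-1-one
Product: 4 (1S,4R,5S)-4-(tert-butyldimethylsilyloxy)-1-(hydroxymethyl)-6-oxabicyclo[3.1.0]hexan-2-one (C5–C6 epoxide on the bottom face)
Conditions: 30% aqueous H2O2, NaOH (cat.), MeOH, −20 to 0 °C
Reagents that add atoms: hydrogen peroxide, OO
Why: Weitz–Scheffer nucleophilic epoxidation in which hydroperoxide adds to C5 on the face opposite the bulky C4 silyloxy group and the enolate closes on oxygen, which sets C5 and C6 with the epoxide trans to O4 and thereby fixes O6 (bottom) and C7 (top) in their final arrangement.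

Step 3
Reactants: 4 (1S,4R,5S)-4-(tert-butyldimethylsilyloxy)-1-(hydroxymethyl)-6-oxabicyclo[3.1.0]hexan-2-one
Product: 5 (2S,3R,4R)-4-(tert-butyldimethylsilyloxy)-2-hydroxy-2-(hydroxymethyl)-3-(4-nitrobenzoyloxy)cyclopentan-1-one
Conditions: 4-O2NC6H4CO2H, Ti(OiPr)4, CH2Cl2, rt; aqueous tartaric acid work-up
Reagents that add atoms: 4-nitrobenzoic acid, O=C(O)c1ccc(cc1)[N+](=O)[O-]
Why: Ti(OiPr)4-mediated opening of a 2,3-epoxy alcohol at its C3 position (here C5) by a carboxylic acid, in which the C7 alkoxide and the epoxide oxygen bind titanium, quaternary α-keto C6 cannot be attacked, and SN2 entry of the carboxylate anti to the breaking C5–O bond inverts C5 and places O5 on top, cis to O4.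

Step 4
Reactants: 5 (2S,3R,4R)-4-(tert-butyldimethylsilyloxy)-2-hydroxy-2-(hydroxymethyl)-3-(4-nitrobenzoyloxy)cyclopentan-1-one
Product: 6 (5S,8R,9R)-8-(tert-butyldimethylsilyloxy)-2,2-dimethyl-9-(4-nitrobenzoyloxy)-1,3-dioxaspiro[4.4]nonan-6-one (O6/O7 acetonide)
Conditions: Me2C(OMe)2, PPTS (cat.), acetone, rt, on the crude diol
Reagents that add atoms: 2,2-dimethoxypropane, COC(C)(C)OC
Why: Acid-catalysed transacetalisation in which the tertiary O6–H and primary O7–H are the only free 1,2-diol (O5 is acylated and trans to O6), so a single spiro-1,3-dioxolane forms and also blocks α-ketol and retro-aldol pathways at C6.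

Step 5
Reactants: 6 (5S,8R,9R)-8-(tert-butyldimethylsilyloxy)-2,2-dimethyl-9-(4-nitrobenzoyloxy)-1,3-dioxaspiro[4.4]nonan-6-one
Product: 7 (5S,8R,9R)-8-(tert-butyldimethylsilyloxy)-9-hydroxy-2,2-dimethyl-1,3-dioxaspiro[4.4]nonan-6-one
Conditions: NaN3, MeOH, 40 °C
Reagents that add atoms: none
Why: Azide-mediated methanolysis of the activated 4-nitrobenzoate runs under essentially neutral conditions, so O5–H is freed without the alkoxide concentrations that would cause silyl migration from O4, retro-aldol cleavage or E1cB loss of the C4 silyloxy group.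

Step 6
Reactants: 7 (5S,8R,9R)-8-(tert-butyldimethylsilyloxy)-9-hydroxy-2,2-dimethyl-1,3-dioxaspiro[4.4]nonan-6-one
Product: 8 (5S,8R,9R)-8-(tert-butyldimethylsilyloxy)-9-(methoxymethoxy)-2,2-dimethyl-1,3-dioxaspiro[4.4]nonan-6-one
Conditions: MOMCl, iPr2NEt, Bu4NI (cat.), CH2Cl2, 0 °C to rt
Reagents that add atoms: chloromethyl methyl ether, COCCl
Why: O-alkylation of the hindered secondary O5–H with the small, highly reactive chloromethyl ether under a hindered amine base gives an acid-labile acetal that is orthogonal to the fluoride-labile O4 silyl ether.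

Step 7
Reactants: 8 (5S,8R,9R)-8-(tert-butyldimethylsilyloxy)-9-(methoxymethoxy)-2,2-dimethyl-1,3-dioxaspiro[4.4]nonan-6-one
Product: 9 (5S,8R,9R)-8-(tert-butyldimethylsilyloxy)-9-(methoxymethoxy)-2,2-dimethyl-6-(trimethylsilyloxy)-1,3-dioxaspiro[4.4]non-6-ene (C1=C3 silyl enol ether)
Conditions: TMSOTf, Et3N, CH2Cl2, −20 to 0 °C
Reagents that add atoms: trimethylsilyl trifluoromethanesulfonate, C[Si](C)(C)OS(=O)(=O)C(F)(F)F
Why: Soft enolisation with O-silylation can occur only toward C3 because C6 bears no hydrogen, and the triflate/amine conditions avoid a free enolate that could expel the C4 silyloxy group.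

Step 8
Reactants: 9 silyl enol ether (C1=C3); 10 diiodomethane
Product: 11 1-(trimethylsilyloxy)bicyclo[3.1.0]hexane with the C1–C2–C3 cyclopropane on the bottom face and O4 silyl ether (top) and O5 methoxymethyl ether (top) and O6/O7 spiro-acetonide (O6 bottom)
Conditions: Et2Zn, CH2I2, CH2Cl2, 0 °C to rt
Reagents that add atoms: diiodomethane, ICI
Why: Simmons–Smith cyclopropanation of the electron-rich silyl enol ether delivers the C2 methylene across C1=C3, expected on the face opposite O4, and the two new stereocentres vanish in step 9, so either facial outcome is acceptable.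

Step 9
Reactants: 11 1-(trimethylsilyloxy)bicyclo[3.1.0]hexane precursor
Product: 13 enone (5S,9R,10R)-9-(tert-butyldimethylsilyloxy)-10-(methoxymethoxy)-2,2-dimethyl-1,3-dioxaspiro[4.5]dec-7-en-6-one, via β-chloro ketone 12 (not isolated)
Conditions: FeCl3, pyridine, DMF, 0 °C to rt; then NaOAc, MeOH, 60 °C
Reagents that add atoms: none
Why: One-electron oxidation of the siloxycyclopropane by FeCl3 gives an oxygen-centred radical cation whose strain-driven β-scission breaks the C1–C3 ring-fusion bond, creating the C1 carbonyl and a secondary radical at C3; chlorine transfer from a second FeCl3 gives β-chloro ketone 12, and acetate-induced E1cB loss of HCl then forms C2=C3. The closest known reaction type is the Ito–Saegusa FeCl3 ring expansion of 1-siloxybicyclo[n.1.0]alkanes to cycloalk-2-enones. The six-membered carbocycle is closed not by a cyclisation but by ring enlargement: when the bond shared by the five- and three-membered rings breaks, C2 becomes a member of the merged six-membered ring. No stereocentre is created, since the C3 chloride is lost again and C4, C5 and C6 are untouched. The step needs cleavage of the internal rather than the external cyclopropane bond, secured by the more stable secondary ring radical, and a single enone regiochemistry, secured earlier because quaternary C6 allowed the enol ether only toward C3; DMF and pyridine temper the Lewis acidity so that the silyl ether and the two acetals should survive.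

Step 10
Reactants: 13 enone (C1 ketone, C2=C3)
Product: 14 allylic alcohol with O1–H on top (1S) and C4 to C6 unchanged
Conditions: NaBH4, CeCl3·7H2O, MeOH, −78 °C
Reagents that add atoms: none
Why: Luche 1,2-reduction in which, in the half-chair that keeps O5 and O6 trans-diaxial, the top face of the carbonyl is screened by the axial O5 acetal and by C7, so hydride should enter from the O6 face and set C1 as (S) with O1 on top, cis to C7 and trans to O6.

Step 11
Reactants: 14 allylic alcohol (O1–H free, O4 silylated)
Product: 15 diol with O1–H and O4–H free, O5 methoxymethyl ether and O6/O7 acetonide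
Conditions: TBAF, THF, 0 °C; aqueous NH4Cl
Reagents that add atoms: none
Why: Fluoride-induced Si–O cleavage frees the allylic O4–H while the acetal groups on O5, O6 and O7 are inert and no ester is yet present that could migrate.

Step 12
Reactants: 15 diol; 16 benzoyl chloride
Product: 17 O1,O4-dibenzoate with O5 methoxymethyl ether and O6/O7 acetonide
Conditions: BzCl, pyridine, DMAP (cat.), CH2Cl2, 0 °C to rt
Reagents that add atoms: benzoyl chloride, O=C(Cl)c1ccccc1
Why: DMAP-catalysed acylation esterifies the two free secondary allylic hydroxyls O1 and O4 with retention of configuration while O5, O6 and O7 stay masked.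

Step 13
Reactants: 17 protected dibenzoate
Product: 18 [(1S,4R,5R,6S)-4-(benzoyloxy)-5,6-dihydroxy-6-(hydroxymethyl)cyclohex-2-en-1-yl] benzoate (target)
Conditions: TFA/H2O (9:1), 0 °C to rt
Reagents that add atoms: none
Why: Acid-catalysed acetal hydrolysis removes the isopropylidene group and the methoxymethyl ether in one operation, while benzoates are acid-stable and benzoyl migration, which is base-promoted, should be slow at low pH and low temperature.

Compound list

1 | (R)-4-(tert-butyldimethylsilyloxy)cyclopent-2-en-1-one | O=C1C[C@@H](O[Si](C)(C)C(C)(C)C)C=C1 | starting material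
2 | formaldehyde | C=O | starting material
3 | (R)-4-(tert-butyldimethylsilyloxy)-2-(hydroxymethyl)cyclopent-2-en-1-one | O=C1C[C@@H](O[Si](C)(C)C(C)(C)C)C=C1CO | intermediate
4 | (1S,4R,5S)-4-(tert-butyldimethylsilyloxy)-1-(hydroxymethyl)-6-oxabicyclo[3.1.0]hexan-2-one | O=C1C[C@@H](O[Si](C)(C)C(C)(C)C)[C@@H]2O[C@]12CO | intermediate
5 | (2S,3R,4R)-4-(tert-butyldimethylsilyloxy)-2-hydroxy-2-(hydroxymethyl)-3-(4-nitrobenzoyloxy)cyclopentan-1-one | O=C1C[C@@H](O[Si](C)(C)C(C)(C)C)[C@@H](OC(=O)c2ccc(cc2)[N+](=O)[O-])[C@@]1(O)CO | intermediate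
6 | (5S,8R,9R)-8-(tert-butyldimethylsilyloxy)-2,2-dimethyl-9-(4-nitrobenzoyloxy)-1,3-dioxaspiro[4.4]nonan-6-one | O=C1C[C@@H](O[Si](C)(C)C(C)(C)C)[C@@H](OC(=O)c2ccc(cc2)[N+](=O)[O-])[C@@]1(OC3(C)C)CO3 | intermediate
7 | (5S,8R,9R)-8-(tert-butyldimethylsilyloxy)-9-hydroxy-2,2-dimethyl-1,3-dioxaspiro[4.4]nonan-6-one | O=C1C[C@@H](O[Si](C)(C)C(C)(C)C)[C@@H](O)[C@@]1(OC2(C)C)CO2 | intermediate
8 | (5S,8R,9R)-8-(tert-butyldimethylsilyloxy)-9-(methoxymethoxy)-2,2-dimethyl-1,3-dioxaspiro[4.4]nonan-6-one | O=C1C[C@@H](O[Si](C)(C)C(C)(C)C)[C@@H](OCOC)[C@@]1(OC2(C)C)CO2 | intermediate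
9 | (5S,8R,9R)-8-(tert-butyldimethylsilyloxy)-9-(methoxymethoxy)-2,2-dimethyl-6-(trimethylsilyloxy)-1,3-dioxaspiro[4.4]non-6-ene | C[Si](C)(C)OC1=C[C@@H](O[Si](C)(C)C(C)(C)C)[C@@H](OCOC)[C@@]1(OC2(C)C)CO2 | intermediate
10 | diiodomethane | ICI | starting material
11 | 1-(trimethylsilyloxy)bicyclo[3.1.0]hexane, cyclopropane CH2 (C2) on the bottom face, O4 tert-butyldimethylsilyl ether, O5 methoxymethyl ether, O6/O7 acetonide | C[Si](C)(C)O[C@@]12C[C@@H]1[C@@H](O[Si](C)(C)C(C)(C)C)[C@@H](OCOC)[C@@]2(OC3(C)C)CO3 | intermediate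
12 | 3-chlorocyclohexanone (C1 ketone, C3 chloride of either configuration), O4 silyl ether, O5 methoxymethyl ether, O6/O7 acetonide | O=C1CC(Cl)[C@@H](O[Si](C)(C)C(C)(C)C)[C@@H](OCOC)[C@@]1(OC2(C)C)CO2 | intermediate
13 | (5S,9R,10R)-9-(tert-butyldimethylsilyloxy)-10-(methoxymethoxy)-2,2-dimethyl-1,3-dioxaspiro[4.5]dec-7-en-6-one | O=C1C=C[C@@H](O[Si](C)(C)C(C)(C)C)[C@@H](OCOC)[C@@]1(OC2(C)C)CO2 | intermediate
14 | allylic alcohol from 13, C1 (S), O1–H on top, cis to C7 and trans to O6 | O[C@H]1C=C[C@@H](O[Si](C)(C)C(C)(C)C)[C@@H](OCOC)[C@@]1(OC2(C)C)CO2 | intermediate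
15 | 1,4-diol (O1–H and O4–H free, both on top), O5 methoxymethyl ether, O6/O7 acetonide | O[C@H]1C=C[C@@H](O)[C@@H](OCOC)[C@@]1(OC2(C)C)CO2 | intermediate
16 | benzoyl chloride | O=C(Cl)c1ccccc1 | starting material
17 | O1,O4-dibenzoate, O5 methoxymethyl ether, O6/O7 acetonide | O=C(O[C@H]1C=C[C@@H](OC(=O)c2ccccc2)[C@@H](OCOC)[C@@]1(OC3(C)C)CO3)c1ccccc1 | intermediate
18 | [(1S,4R,5R,6S)-4-(benzoyloxy)-5,6-dihydroxy-6-(hydroxymethyl)cyclohex-2-en-1-yl] benzoate | O=C(O[C@H]1C=C[C@@H](OC(=O)c2ccccc2)[C@@H](O)[C@@]1(O)CO)c1ccccc1 | target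

Total step count: 13. Longest linear sequence: 13 steps (1 to 18).

Steps most likely to fail

Step 9. The trivalent-iron oxidation may be outrun by acid-induced protodesilylation of the cyclopropanol ether, by cleavage of the external C1–C2 bond, or by loss of the acetal groups in the Lewis-acidic medium. The fallback replaces the cyclopropane fragmentation by a diazo homologation and sets out from ketone 8. Trimethylsilyldiazomethane with BF3·OEt2 at −78 °C inserts a methylene between C1 and C3, the unhindered C3 methylene migrating in preference to quaternary, oxygen-bearing C6, to give the 2-(trimethylsilyl)cyclohexanone F1. This loses its C-silyl group on work-up to give the ring-expanded cyclohexanone F2. TMSOTf/Et3N converts F2 into the only possible silyl enol ether F3, and Saegusa–Ito dehydrogenation with Pd(OAc)2 in MeCN rejoins the route at enone 13.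

Step 3. The carboxylate must enter at C5 on the face that carries the O4 silyl ether, so the opening may be slow and be overtaken by isopropoxide transfer, Payne-type isomerisation or acyl migration. The fallback delivers the oxygen intramolecularly from C7 and sets out from epoxide 4. Boc2O/DMAP gives the O7 tert-butyl carbonate F4. BF3·OEt2 at low temperature lets the carbonate carbonyl oxygen attack C5 from the top face, where C7 sits (quaternary α-keto C6 is not attackable), with loss of 2-methylpropene, giving the six-membered O5/O7 cyclic carbonate F5 with O6–H free. Brief methanolysis (K2CO3, MeOH, 0 °C) gives the triol F6. Me2C(OMe)2/PPTS, which favours the five-membered dioxolane on the O6/O7 1,2-diol over the six-membered O5/O7 acetal, rejoins the route at alcohol 7.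

Step 10. Facial selectivity of hydride addition may be poor or reversed, because attack anti to the axial C6–O6 bond (Felkin–Anh) competes with the sterically favoured approach and would give the C1 epimer. The fallback accepts that epimer and corrects it while installing the ester; it sets out from enone 13. The C1-epimeric allylic alcohol F7 undergoes a Mitsunobu reaction (PhCO2H, DIAD, PPh3), which introduces the O1 benzoate with inversion to give the O1-benzoate O4-silyl ether F8. HF·pyridine gives the O1-benzoate O4-alcohol F9, and benzoylation of O4 (BzCl, pyridine, DMAP) rejoins the route at dibenzoate 17.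

Further compounds

F1 | step 9 | 2-(trimethylsilyl)cyclohexanone from homologation of 8 (C2 of either configuration) | O=C1C([Si](C)(C)C)C[C@@H](O[Si](C)(C)C(C)(C)C)[C@@H](OCOC)[C@@]1(OC2(C)C)CO2
F2 | step 9 | ring-expanded cyclohexanone (C1 ketone, C2 and C3 methylene) | O=C1CC[C@@H](O[Si](C)(C)C(C)(C)C)[C@@H](OCOC)[C@@]1(OC2(C)C)CO2
F3 | step 9 | trimethylsilyl enol ether of F2 (C1=C2) | C[Si](C)(C)OC1=CC[C@@H](O[Si](C)(C)C(C)(C)C)[C@@H](OCOC)[C@@]1(OC2(C)C)CO2
F4 | step 3 | O7 tert-butyl carbonate of epoxide 4 | O=C1C[C@@H](O[Si](C)(C)C(C)(C)C)[C@@H]2O[C@]12COC(=O)OC(C)(C)C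
F5 | step 3 | O5/O7 cyclic carbonate with free O6–H | O=C1C[C@@H](O[Si](C)(C)C(C)(C)C)[C@H]2OC(=O)OC[C@@]12O
F6 | step 3 | (2S,3R,4R)-4-(tert-butyldimethylsilyloxy)-2,3-dihydroxy-2-(hydroxymethyl)cyclopentan-1-one | O=C1C[C@@H](O[Si](C)(C)C(C)(C)C)[C@@H](O)[C@@]1(O)CO
F7 | step 10 | C1 epimer of allylic alcohol 14 (O1–H on the bottom face) | O[C@@H]1C=C[C@@H](O[Si](C)(C)C(C)(C)C)[C@@H](OCOC)[C@@]1(OC2(C)C)CO2
F8 | step 10 | O1 benzoate (C1 S) with O4 silyl ether | O=C(O[C@H]1C=C[C@@H](O[Si](C)(C)C(C)(C)C)[C@@H](OCOC)[C@@]1(OC2(C)C)CO2)c1ccccc1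
F9 | step 10 | O1 benzoate (C1 S) with free O4–H | O=C(O[C@H]1C=C[C@@H](O)[C@@H](OCOC)[C@@]1(OC2(C)C)CO2)c1ccccc1
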